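The positions are numbered as in azulene (C3 bears the isopropyl group, C8a the angular methyl). The seven-membered ring carries its functionalised edges, C6–C7 (epoxide) and C3a–C4 (H, OH), in the 1,4-pattern of a cyclohepta-1,4-diene, the product type of a divinylcyclopropane Cope rearrangement. The route rests on one rhodium-carbenoid cascade: vinyldiazoacetate 6 cyclopropanates the vinyl group of the achiral dienyl ketal 4 (C5–C6 bond), and strain release then drives a [3,3] shift that forges the quaternary C8–C8a bond, with C8a set by the chiral catalyst. All other stereocentres are relayed from the angular methyl: hydroboration, isopropyl addition to the C3 ketone, hydroxyl-directed epoxidation.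

Key step: step 4

Remark: α denotes the face of the bicycle opposite to the C8a methyl group; the target is (3R,3aS,4S,6R,7S,8aR) in this numbering, with the epoxide, C3a–H, C4–OH and the isopropyl group α and the ester oxygen β.

Assumption: the sense of induction of the prolinate catalyst is taken from the facial model established for styrene cyclopropanation (the S catalyst gives (1R,2S)-cyclopropanes from aryldiazoacetates). On that model Rh2(S-DOSP)4 should give cyclopropane 7 and hence (8aR)-8. If the sense proved opposite, Rh2(R-DOSP)4 would be used with no other change.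

Step 1
Reactants: 1 2-bromo-3-methylcyclopent-2-en-1-one
Product: 2 6-bromo-7-methyl-1,4-dioxaspiro[4.4]non-6-ene
Conditions: ethylene glycol, p-TsOH·H2O (cat.), benzene, reflux, Dean–Stark
Reagents that add atoms: ethylene glycol, OCCO
Why: Acid-catalysed ketalisation with azeotropic removal of water masks the C3 carbonyl, which would otherwise make the diene electron-poor towards the electrophilic carbenoid, and the vinylic bromine keeps the double bond in place as in the ketalisation of 2-bromocyclopent-2-enone.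

Step 2
Reactants: 2 6-bromo-7-methyl-1,4-dioxaspiro[4.4]non-6-ene; 3 4,4,5,5-tetramethyl-2-vinyl-1,3,2-dioxaborolane
Product: 4 6-ethenyl-7-methyl-1,4-dioxaspiro[4.4]non-6-ene
Conditions: Pd(dppf)Cl2·CH2Cl2 (5 mol %), K3PO4, 1,4-dioxane/H2O, 80 °C
Reagents that add atoms: 3 4,4,5,5-tetramethyl-2-vinyl-1,3,2-dioxaborolane, C=CB1OC(C)(C)C(C)(C)O1
Why: Suzuki–Miyaura coupling of the alkenyl bromide with the vinylboronate should deliver the semicyclic 1,3-diene, the ketal being stable to the basic medium.

Step 3
Reactants: 5 methyl but-3-enoate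
Product: 6 methyl 2-diazobut-3-enoate
Conditions: 4-acetamidobenzenesulfonyl azide, DBU, MeCN, 0 °C; extracted into pentane and used at once
Reagents that add atoms: 4-acetamidobenzenesulfonyl azide, CC(=O)Nc1ccc(cc1)S(=O)(=O)N=[N+]=[N-]
Why: Regitz diazo transfer to the methylene activated by both the ester and the vinyl group gives the vinyldiazoacetate, which is used cold and immediately because it slowly electrocyclises to a pyrazole.

Step 4
Reactants: 4 6-ethenyl-7-methyl-1,4-dioxaspiro[4.4]non-6-ene; 6 methyl 2-diazobut-3-enoate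
Product: 8 methyl (8aR)-3,3-(ethylenedioxy)-8a-methyl-1,2,3,5,8,8a-hexahydroazulene-6-carboxylate, via cis-divinylcyclopropane ester 7 (not isolated)
Conditions: Rh2(S-DOSP)4 [dirhodium tetrakis((S)-N-(4-dodecylphenylsulfonyl)prolinate)] (1 mol %), pentane, −78 °C → rt, slow addition of 6 (1.5 equiv); then toluene, 100 °C
Reagents that add atoms: 6 methyl 2-diazobut-3-enoate, C=CC(=[N+]=[N-])C(=O)OC
Why: The dirhodium prolinate turns 6 into a donor/acceptor vinylcarbenoid that cyclopropanates the terminal vinyl group of 4, forming C5–C6 and, transiently, C4–C6 to give the cis-divinylcyclopropane 7; release of cyclopropane strain then drives a [3,3] (Cope) shift through the boat transition state, cleaving C4–C6 and forming the quaternary C8–C8a bond. The closest known reaction type is the tandem cyclopropanation/Cope rearrangement (formal (4+3) cycloaddition) of vinyldiazoacetates with 1,3-dienes under Rh2(DOSP)4 catalysis. The three-membered ring closes by (2+1) carbene transfer, and the seven-membered ring closes by sigmatropic ring expansion of the cis-divinylcyclopropane rather than by direct cyclisation. The two cyclopropane stereocentres are set by the chiral catalyst, and C8a is set by chirality transfer, because the endo boat geometry (the only one that leads to two cis ring alkenes) presents a single face of the ring alkene to the migrating vinyl terminus. The step needs site selectivity (the tetrasubstituted ring alkene is sterically closed to the carbenoid), cis selectivity (the alkene substituent ends syn to the vinyl donor of a donor/acceptor carbenoid) and enantioselectivity (catalyst); the inward-pointing C8a methyl slows the Cope step, hence the thermal finish.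

Step 5
Reactants: 8 methyl (8aR)-3,3-(ethylenedioxy)-8a-methyl-1,2,3,5,8,8a-hexahydroazulene-6-carboxylate
Product: 10 methyl (3aS,4S,8aR)-3,3-(ethylenedioxy)-4-hydroxy-8a-methyl-1,2,3,3a,4,5,8,8a-octahydroazulene-6-carboxylate, via C4-alkylborane 9 (not isolated)
Conditions: BH3·THF (1.2 equiv), THF, 0 °C → rt; then 30% H2O2, 1 M NaOH, 0 °C, short contact
Reagents that add atoms: hydrogen peroxide, OO
Why: Hydroboration–oxidation adds H and B syn across the electron-rich C3a=C4 alkene, with boron at the less substituted C4 and from the α-face away from the angular methyl (the outcome known for 5-ene steroids), so that C3a–H and C4–OH are both α (trans ring fusion) after oxidation with retention, while the electron-poor enoate should react more slowly.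

Step 6
Reactants: 10 methyl (3aS,4S,8aR)-3,3-(ethylenedioxy)-4-hydroxy-8a-methyl-1,2,3,3a,4,5,8,8a-octahydroazulene-6-carboxylate
Product: 11 methyl (3aS,4S,8aR)-4-(tert-butyldimethylsilyloxy)-3,3-(ethylenedioxy)-8a-methyl-1,2,3,3a,4,5,8,8a-octahydroazulene-6-carboxylate
Conditions: TBSOTf, 2,6-lutidine, CH2Cl2, −78 → 0 °C
Reagents that add atoms: tert-butyldimethylsilyl triflate, CC(C)(C)[Si](C)(C)OS(=O)(=O)C(F)(F)F
Why: Silylation of the hindered secondary alcohol under buffered conditions protects C4–OH through the hydride steps and, later, keeps it from competing with the tertiary alkoxide for the acyl chloride.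

Step 7
Reactants: 11 methyl (3aS,4S,8aR)-4-(tert-butyldimethylsilyloxy)-3,3-(ethylenedioxy)-8a-methyl-1,2,3,3a,4,5,8,8a-octahydroazulene-6-carboxylate
Product: 12 [(3aS,4S,8aR)-4-(tert-butyldimethylsilyloxy)-3,3-(ethylenedioxy)-8a-methyl-1,2,3,3a,4,5,8,8a-octahydroazulen-6-yl]methanol
Conditions: i-Bu2AlH (2.5 equiv), CH2Cl2, −78 °C; aq. potassium sodium tartrate work-up
Reagents that add atoms: none
Why: 1,2-Reduction of the conjugated ester with i-Bu2AlH gives the primary allylic alcohol without touching the alkene, the silyl ether or the ketal.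

Step 8
Reactants: 12 [(3aS,4S,8aR)-4-(tert-butyldimethylsilyloxy)-3,3-(ethylenedioxy)-8a-methyl-1,2,3,3a,4,5,8,8a-octahydroazulen-6-yl]methanol
Product: 14 (3aS,4S,8aR)-4-(tert-butyldimethylsilyloxy)-3,3-(ethylenedioxy)-6,8a-dimethyl-1,2,3,3a,4,5,8,8a-octahydroazulene, via allylic sulfate monoester 13 (not isolated)
Conditions: SO3·pyridine, THF, 0 °C; then LiAlH4, 0 °C → rt
Reagents that add atoms: none
Why: Reductive deoxygenation of a primary allylic alcohol through its sulfate monoester relies on direct hydride displacement at the unhindered primary carbon, which turns the former ester carbon into the C6 methyl group and leaves the C6=C7 alkene in place.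

Step 9
Reactants: 14 (3aS,4S,8aR)-4-(tert-butyldimethylsilyloxy)-3,3-(ethylenedioxy)-6,8a-dimethyl-1,2,3,3a,4,5,8,8a-octahydroazulene
Product: 15 (3aS,4S,8aR)-4-(tert-butyldimethylsilyloxy)-6,8a-dimethyl-2,3a,4,5,8,8a-hexahydroazulen-3(1H)-one
Conditions: PPTS (20 mol %), acetone/H2O (9:1), 50 °C
Reagents that add atoms: water, O
Why: Mild acid-catalysed ketal hydrolysis frees the C3 ketone, and the weak acid is chosen so that the secondary silyl ether, the trisubstituted alkene and the C3a configuration next to the new carbonyl are not disturbed.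

Step 10
Reactants: 16 vanillic acid (4-hydroxy-3-methoxybenzoic acid)
Product: 18 4-(tert-butyldimethylsilyloxy)-3-methoxybenzoic acid, via bis-silylated vanillic acid 17 (not isolated)
Conditions: TBSCl (2.4 equiv), imidazole, DMF, rt; then AcOH, THF/H2O, rt
Reagents that add atoms: tert-butyldimethylsilyl chloride, CC(C)(C)[Si](C)(C)Cl
Why: Exhaustive silylation followed by selective hydrolysis of the far more labile silyl ester leaves the phenol protected as its silyl ether, a group that cannot transfer an acyl unit to an alkoxide later.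

Step 11
Reactants: 18 4-(tert-butyldimethylsilyloxy)-3-methoxybenzoic acid
Product: 19 4-(tert-butyldimethylsilyloxy)-3-methoxybenzoyl chloride
Conditions: (COCl)2, DMF (cat.), CH2Cl2, 0 °C → rt; concentrated and used crude
Reagents that add atoms: oxalyl chloride, O=C(Cl)C(=O)Cl
Why: Acid chloride formation through the Vilsmeier-type chloroiminium intermediate proceeds under conditions that the aryl silyl ether tolerates.

Step 12
Reactants: 15 (3aS,4S,8aR)-4-(tert-butyldimethylsilyloxy)-6,8a-dimethyl-2,3a,4,5,8,8a-hexahydroazulen-3(1H)-one; 20 isopropylmagnesium chloride; 19 4-(tert-butyldimethylsilyloxy)-3-methoxybenzoyl chloride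
Product: 22 (3R,3aS,4S,8aR)-4-(tert-butyldimethylsilyloxy)-3-isopropyl-6,8a-dimethyl-1,2,3,3a,4,5,8,8a-octahydroazulen-3-yl 4-(tert-butyldimethylsilyloxy)-3-methoxybenzoate, via chloromagnesium alkoxide 21 (not isolated)
Conditions: LaCl3·2LiCl (1.0 equiv), THF, 0 °C, then 20 (1.3 equiv); then 19 (2.5 equiv), DMAP (0.2 equiv), 0 → 40 °C
Reagents that add atoms: 20 isopropylmagnesium chloride, CC(C)[Mg]Cl; 19 4-(tert-butyldimethylsilyloxy)-3-methoxybenzoyl chloride, COc1cc(C(=O)Cl)ccc1O[Si](C)(C)C(C)(C)C
Why: Lanthanum-promoted Grignard 1,2-addition suppresses enolisation and β-hydride reduction, the nucleophile should enter from the α-face of the trans-fused cyclopentanone anti to the axial C8a methyl (as in additions to ring-D oxo steroids) to set C3 with O β and isopropyl α, and the hindered tertiary alkoxide is trapped in the same flask by the aroyl chloride (alkoxide acylation).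

Step 13
Reactants: 22 (3R,3aS,4S,8aR)-4-(tert-butyldimethylsilyloxy)-3-isopropyl-6,8a-dimethyl-1,2,3,3a,4,5,8,8a-octahydroazulen-3-yl 4-(tert-butyldimethylsilyloxy)-3-methoxybenzoate
Product: 23 (3R,3aS,4S,8aR)-4-hydroxy-3-isopropyl-6,8a-dimethyl-1,2,3,3a,4,5,8,8a-octahydroazulen-3-yl 4-hydroxy-3-methoxybenzoate
Conditions: HF·pyridine (excess), pyridine, THF, 0 °C → rt
Reagents that add atoms: none
Why: Fluoride-mediated cleavage of both silyl ethers under buffered, non-basic conditions should free the C4 hydroxyl and the phenol without 1,3-acyl migration from the tertiary to the secondary oxygen.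

Step 14
Reactants: 23 (3R,3aS,4S,8aR)-4-hydroxy-3-isopropyl-6,8a-dimethyl-1,2,3,3a,4,5,8,8a-octahydroazulen-3-yl 4-hydroxy-3-methoxybenzoate
Product: 24 (3R,3aS,4S,6R,7S,8aR)-6,7-epoxy-4-hydroxy-3-isopropyl-6,8a-dimethyldecahydroazulen-3-yl 4-hydroxy-3-methoxybenzoate (CNP0315707.1)
Conditions: VO(acac)2 (5 mol %), t-BuOOH (1.5 equiv, decane solution), CH2Cl2, 0 °C → rt
Reagents that add atoms: tert-butyl hydroperoxide, CC(C)(C)OO
Why: Vanadium-catalysed hydroxyl-directed epoxidation delivers oxygen to the C6=C7 alkene from the face of the homoallylic C4 hydroxyl (α), a face that the β angular methyl also leaves open, which sets C6 and C7, and the acyl-deactivated phenol and the hindered ester should be inert.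

Compound list
1 | 2-bromo-3-methylcyclopent-2-en-1-one | CC1=C(Br)C(=O)CC1 | starting material
2 | 6-bromo-7-methyl-1,4-dioxaspiro[4.4]non-6-ene | CC1=C(Br)C2(CC1)OCCO2 | intermediate
3 | 4,4,5,5-tetramethyl-2-vinyl-1,3,2-dioxaborolane | C=CB1OC(C)(C)C(C)(C)O1 | starting material
4 | 6-ethenyl-7-methyl-1,4-dioxaspiro[4.4]non-6-ene | C=CC1=C(C)CCC12OCCO2 | intermediate
5 | methyl but-3-enoate | C=CCC(=O)OC | starting material
6 | methyl 2-diazobut-3-enoate | C=CC(=[N+]=[N-])C(=O)OC | intermediate
7 | methyl (1S,2S)-1-ethenyl-2-(7-methyl-1,4-dioxaspiro[4.4]non-6-en-6-yl)cyclopropane-1-carboxylate (vinyl and cyclopentenyl cis) | C=C[C@@]1(C(=O)OC)C[C@H]1C2=C(C)CCC23OCCO3 | intermediate (not isolated)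
8 | methyl (8aR)-3,3-(ethylenedioxy)-8a-methyl-1,2,3,5,8,8a-hexahydroazulene-6-carboxylate | O1CCOC12CC[C@]3(C)CC=C(C(=O)OC)CC=C32 | intermediate
9 | C4-alkylborane of 8 (BH2 at C4 and the new C3a–H both α) | O1CCOC12CC[C@]3(C)CC=C(C(=O)OC)C[C@H](B)[C@H]32 | intermediate (not isolated)
10 | methyl (3aS,4S,8aR)-3,3-(ethylenedioxy)-4-hydroxy-8a-methyl-1,2,3,3a,4,5,8,8a-octahydroazulene-6-carboxylate | O1CCOC12CC[C@]3(C)CC=C(C(=O)OC)C[C@H](O)[C@H]32 | intermediate
11 | methyl (3aS,4S,8aR)-4-(tert-butyldimethylsilyloxy)-3,3-(ethylenedioxy)-8a-methyl-1,2,3,3a,4,5,8,8a-octahydroazulene-6-carboxylate | O1CCOC12CC[C@]3(C)CC=C(C(=O)OC)C[C@H](O[Si](C)(C)C(C)(C)C)[C@H]32 | intermediate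
12 | [(3aS,4S,8aR)-4-(tert-butyldimethylsilyloxy)-3,3-(ethylenedioxy)-8a-methyl-1,2,3,3a,4,5,8,8a-octahydroazulen-6-yl]methanol | O1CCOC12CC[C@]3(C)CC=C(CO)C[C@H](O[Si](C)(C)C(C)(C)C)[C@H]32 | intermediate
13 | hydrogen sulfate ester of 12 (present as its pyridinium salt) | O1CCOC12CC[C@]3(C)CC=C(COS(=O)(=O)O)C[C@H](O[Si](C)(C)C(C)(C)C)[C@H]32 | intermediate (not isolated)
14 | (3aS,4S,8aR)-4-(tert-butyldimethylsilyloxy)-3,3-(ethylenedioxy)-6,8a-dimethyl-1,2,3,3a,4,5,8,8a-octahydroazulene | O1CCOC12CC[C@]3(C)CC=C(C)C[C@H](O[Si](C)(C)C(C)(C)C)[C@H]32 | intermediate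
15 | (3aS,4S,8aR)-4-(tert-butyldimethylsilyloxy)-6,8a-dimethyl-2,3a,4,5,8,8a-hexahydroazulen-3(1H)-one | O=C1CC[C@]2(C)CC=C(C)C[C@H](O[Si](C)(C)C(C)(C)C)[C@H]21 | intermediate
16 | vanillic acid | COc1cc(C(=O)O)ccc1O | starting material
17 | tert-butyldimethylsilyl 4-(tert-butyldimethylsilyloxy)-3-methoxybenzoate | COc1cc(C(=O)O[Si](C)(C)C(C)(C)C)ccc1O[Si](C)(C)C(C)(C)C | intermediate (not isolated)
18 | 4-(tert-butyldimethylsilyloxy)-3-methoxybenzoic acid | COc1cc(C(=O)O)ccc1O[Si](C)(C)C(C)(C)C | intermediate
19 | 4-(tert-butyldimethylsilyloxy)-3-methoxybenzoyl chloride | COc1cc(C(=O)Cl)ccc1O[Si](C)(C)C(C)(C)C | intermediate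
20 | isopropylmagnesium chloride | CC(C)[Mg]Cl | starting material
21 | chloromagnesium (3R,3aS,4S,8aR)-4-(tert-butyldimethylsilyloxy)-3-isopropyl-6,8a-dimethyl-1,2,3,3a,4,5,8,8a-octahydroazulen-3-olate | Cl[Mg]O[C@@]1(C(C)C)CC[C@]2(C)CC=C(C)C[C@H](O[Si](C)(C)C(C)(C)C)[C@H]21 | intermediate (not isolated)
22 | (3R,3aS,4S,8aR)-4-(tert-butyldimethylsilyloxy)-3-isopropyl-6,8a-dimethyl-1,2,3,3a,4,5,8,8a-octahydroazulen-3-yl 4-(tert-butyldimethylsilyloxy)-3-methoxybenzoate | COc1cc(C(=O)O[C@@]2(C(C)C)CC[C@]3(C)CC=C(C)C[C@H](O[Si](C)(C)C(C)(C)C)[C@H]32)ccc1O[Si](C)(C)C(C)(C)C | intermediate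
23 | (3R,3aS,4S,8aR)-4-hydroxy-3-isopropyl-6,8a-dimethyl-1,2,3,3a,4,5,8,8a-octahydroazulen-3-yl 4-hydroxy-3-methoxybenzoate | COc1cc(C(=O)O[C@@]2(C(C)C)CC[C@]3(C)CC=C(C)C[C@H](O)[C@H]32)ccc1O | intermediate
24 | (3R,3aS,4S,6R,7S,8aR)-6,7-epoxy-4-hydroxy-3-isopropyl-6,8a-dimethyldecahydroazulen-3-yl 4-hydroxy-3-methoxybenzoate | COc1cc(C(=O)O[C@@]2(C(C)C)CC[C@]3(C)C[C@@H]4O[C@]4(C)C[C@H](O)[C@H]32)ccc1O | target

Total step count: 14. Longest linear sequence: 11 steps (1, 2, 4, 5, 6, 7, 8, 9, 12, 13, 14); steps 3, 10 and 11 prepare the two side components.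

Steps most likely to fail

Step 4. The unsubstituted vinyldiazoacetate may cyclise to a pyrazole or dimerise before carbene transfer. Facial discrimination by the catalyst may be insufficient with this hindered diene. During the slow Cope step the cyclopropane may epimerise, which would erode enantiopurity. The fallback sets out from 4 and changes the three-carbon partner to a stabilised 2-siloxyvinyl carbenoid. Diazo transfer to commercial methyl acetoacetate (4-acetamidobenzenesulfonyl azide, Et3N, MeCN) would give methyl 2-diazo-3-oxobutanoate F1. O-Silylation (TBSOTf, Et3N, CH2Cl2, 0 °C) would give methyl 3-(tert-butyldimethylsilyloxy)-2-diazobut-3-enoate F2, which does not cyclise on standing. With 4 and Rh2(S-PTAD)4 [dirhodium tetrakis((S)-(1-adamantyl)(phthalimido)acetate)] in hexane, followed by warming, the same cyclopropanation/Cope cascade should give methyl (8aR)-7-(tert-butyldimethylsilyloxy)-3,3-(ethylenedioxy)-8a-methyl-1,2,3,5,8,8a-hexahydroazulene-6-carboxylate F3. CsF and PhNTf2 in DME would convert the silyl enol ether into methyl (8aR)-3,3-(ethylenedioxy)-8a-methyl-7-(trifluoromethylsulfonyloxy)-1,2,3,5,8,8a-hexahydroazulene-6-carboxylate F4. Reduction of the enol triflate (Pd(OAc)2, PPh3, HCO2H, Bu3N, DMF, 60 °C) comes back to the route at 8.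

Step 12. Enolisation or β-hydride reduction may win over addition at the hindered ketone, attack may occur from the wrong face, silanol may be lost from the β-silyloxy ketone, and acyl transfer to the very hindered alkoxide may stay incomplete. The fallback sets out from 15 and separates the events, using an sp2 nucleophile that has no β-hydrogen to transfer. Isopropenylmagnesium bromide with CeCl3 (THF, −78 °C) would give (3S,3aS,4S,8aR)-4-(tert-butyldimethylsilyloxy)-6,8a-dimethyl-3-(prop-1-en-2-yl)-1,2,3,3a,4,5,8,8a-octahydroazulen-3-ol F5, which is isolated so that the configuration at C3 can be checked. Acylation of its potassium alkoxide (KN(SiMe3)2, THF, −78 °C, then 19) would give (3S,3aS,4S,8aR)-4-(tert-butyldimethylsilyloxy)-6,8a-dimethyl-3-(prop-1-en-2-yl)-1,2,3,3a,4,5,8,8a-octahydroazulen-3-yl 4-(tert-butyldimethylsilyloxy)-3-methoxybenzoate F6. Selective hydrogenation of the 1,1-disubstituted alkene (H2, RhCl(PPh3)3, benzene), which should leave the trisubstituted ring alkene untouched, comes back to the route at 22.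

Step 5. Borane may reduce or hydroborate the enoate in competition with the hindered ring alkene, and conversion at that alkene may be slow. The fallback sets out from 4 and passes through the siloxy cycloadduct F3 and the enol triflate F4 described above. In F4 the second alkene is a tetrasubstituted, electron-poor β-triflyloxy enoate that borane should not touch. BH3·THF, then NaBO3·4H2O, would give methyl (3aS,4S,8aR)-3,3-(ethylenedioxy)-4-hydroxy-8a-methyl-7-(trifluoromethylsulfonyloxy)-1,2,3,3a,4,5,8,8a-octahydroazulene-6-carboxylate F7. Silylation (TBSOTf, 2,6-lutidine) would give methyl (3aS,4S,8aR)-4-(tert-butyldimethylsilyloxy)-3,3-(ethylenedioxy)-8a-methyl-7-(trifluoromethylsulfonyloxy)-1,2,3,3a,4,5,8,8a-octahydroazulene-6-carboxylate F8. Formate reduction of the enol triflate (Pd(OAc)2, PPh3, HCO2H, Bu3N, DMF) comes back to the route at 11.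

Further compounds
F1 | step 4 | methyl 2-diazo-3-oxobutanoate | CC(=O)C(=[N+]=[N-])C(=O)OC
F2 | step 4 | methyl 3-(tert-butyldimethylsilyloxy)-2-diazobut-3-enoate | C=C(O[Si](C)(C)C(C)(C)C)C(=[N+]=[N-])C(=O)OC
F3 | step 4 | methyl (8aR)-7-(tert-butyldimethylsilyloxy)-3,3-(ethylenedioxy)-8a-methyl-1,2,3,5,8,8a-hexahydroazulene-6-carboxylate | O1CCOC12CC[C@]3(C)CC(O[Si](C)(C)C(C)(C)C)=C(C(=O)OC)CC=C32
F4 | step 4 | methyl (8aR)-3,3-(ethylenedioxy)-8a-methyl-7-(trifluoromethylsulfonyloxy)-1,2,3,5,8,8a-hexahydroazulene-6-carboxylate | O1CCOC12CC[C@]3(C)CC(OS(=O)(=O)C(F)(F)F)=C(C(=O)OC)CC=C32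
F5 | step 12 | (3S,3aS,4S,8aR)-4-(tert-butyldimethylsilyloxy)-6,8a-dimethyl-3-(prop-1-en-2-yl)-1,2,3,3a,4,5,8,8a-octahydroazulen-3-ol | O[C@@]1(C(C)=C)CC[C@]2(C)CC=C(C)C[C@H](O[Si](C)(C)C(C)(C)C)[C@H]21
F6 | step 12 | (3S,3aS,4S,8aR)-4-(tert-butyldimethylsilyloxy)-6,8a-dimethyl-3-(prop-1-en-2-yl)-1,2,3,3a,4,5,8,8a-octahydroazulen-3-yl 4-(tert-butyldimethylsilyloxy)-3-methoxybenzoate | COc1cc(C(=O)O[C@@]2(C(C)=C)CC[C@]3(C)CC=C(C)C[C@H](O[Si](C)(C)C(C)(C)C)[C@H]32)ccc1O[Si](C)(C)C(C)(C)C
F7 | step 5 | methyl (3aS,4S,8aR)-3,3-(ethylenedioxy)-4-hydroxy-8a-methyl-7-(trifluoromethylsulfonyloxy)-1,2,3,3a,4,5,8,8a-octahydroazulene-6-carboxylate | O1CCOC12CC[C@]3(C)CC(OS(=O)(=O)C(F)(F)F)=C(C(=O)OC)C[C@H](O)[C@H]32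
F8 | step 5 | methyl (3aS,4S,8aR)-4-(tert-butyldimethylsilyloxy)-3,3-(ethylenedioxy)-8a-methyl-7-(trifluoromethylsulfonyloxy)-1,2,3,3a,4,5,8,8a-octahydroazulene-6-carboxylate | O1CCOC12CC[C@]3(C)CC(OS(=O)(=O)C(F)(F)F)=C(C(=O)OC)C[C@H](O[Si](C)(C)C(C)(C)C)[C@H]32
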